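**Plan**

- Retrosynthesis: the δ-lactone bond C7–O20 and the C17 methylene are cut last. C9–C10 and C8–C15 are then cut in one relay, which leads back to the ring-C hydroxy aldehyde 21 and the ring-A triol 11, held together by an iPr2Si bridge from O11 to O20. Ring A is cut at C5–C6 ([2,3] shift) and at C4 (Diels–Alder); ring C is cut into acetone and keto ester 15.
- Forward order: ring A, then ring C, then the silaketal. The relay closes a temporary seven-membered 1,3-dioxa-2-silepane ring and ring D (bicyclo[3.2.1]octane). The C15 ketone and C17 methylene follow, and fluoride frees the hydroxyls so that the δ-lactone closes.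
- Enabling feature: both carbons next to the C9–C10 bond carry oxygen (O11 on C11, O20 on C20; O–C11–C9–C10–C20–O), so one silicon atom can tie ring C to ring A across that bond. The C13 side chain stands 1,3 to C8 on ring C, so the enolate left at C8 can close ring D.
- Stereochemistry: C4 from a catalytic enantioselective Diels–Alder reaction; C5 from a CBS-set carbinol through a [2,3]-Wittig–Still shift; C13 from an organocatalytic Michael addition; C11 from a CBS reduction; C9, C10 and C8 in the relay.

Key step: step 14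

Remark: kaurane-type numbering (C1–C20) is used as locants; the catalyst enantiomers in steps 5 and 10 follow the accepted models and would be exchanged for their mirror images if the sense of induction proved opposite; in steps 1 and 9 the sense is to be established on the first run.

**Ring A**

Step 1
Reactants: 1 methacrolein; 2 (1E)-3-{[tert-butyl(dimethyl)silyl]oxy}-N,N-dimethylbuta-1,3-dien-1-amine
Product: 3 (1S,2R)-4-{[tert-butyl(dimethyl)silyl]oxy}-2-(dimethylamino)-1-methylcyclohex-3-ene-1-carbaldehyde
Conditions: (salen)CrSbF6 (5 mol %, enantiomer giving 3), 4 Å MS, CH2Cl2, −40 °C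
Reagents that add atoms: none
Why: Catalytic enantioselective Diels–Alder reaction of a 1-amino-3-siloxydiene with an α-substituted acrolein (Rawal–Jacobsen type); the amino terminus bonds to the α-carbon and the chiral chromium Lewis acid shields one face of the bound enal, which sets the C4 quaternary center (the amino-bearing center is lost in step 2).

Step 2
Reactants: 3
Product: 5 (4S)-4-(hydroxymethyl)-4-methylcyclohex-2-en-1-one, via amino alcohol 4 (not isolated)
Conditions: LiAlH4, Et2O, −78 °C; then 10 % HF in MeCN/H2O, 0 °C to rt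
Reagents that add atoms: none
Why: Hydride reduction of the aldehyde, then acid hydrolysis of the silyl enol ether and β-elimination of dimethylamine give the 4,4-disubstituted cyclohexenone; the quaternary center is not touched.

Step 3
Reactants: 5
Product: 6 (4S)-2,4-bis(hydroxymethyl)-4-methylcyclohex-2-en-1-one
Conditions: 37 % aq. HCHO, DMAP (20 mol %), THF/H2O, rt
Reagents that add atoms: formaldehyde, C=O
Why: Morita–Baylis–Hillman hydroxymethylation at the enone α-carbon (C10); no stereocenter is formed.

Step 4
Reactants: 6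
Product: 7 (4S)-2,4-bis({[tert-butyl(dimethyl)silyl]oxy}methyl)-4-methylcyclohex-2-en-1-one
Conditions: TBSCl, imidazole, DMF, rt
Reagents that add atoms: tert-butyl(chloro)dimethylsilane, CC(C)(C)[Si](C)(C)Cl
Why: Standard silylation of two primary alcohols.

Step 5
Reactants: 7
Product: 8 (1S,4S)-2,4-bis({[tert-butyl(dimethyl)silyl]oxy}methyl)-4-methylcyclohex-2-en-1-ol
Conditions: (R)-Me-CBS (20 mol %), BH3·SMe2, THF, −30 °C
Reagents that add atoms: none
Why: Corey–Bakshi–Shibata reduction under reagent control; the α-substituted alkenyl flank acts as the large group, so the (R)-catalyst should give the (1S)-alcohol, cis to the C4 methyl group, with little influence from the remote quaternary center.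

Step 6
Reactants: 8
Product: 9 tributyl({[(1S,4S)-2,4-bis({[tert-butyl(dimethyl)silyl]oxy}methyl)-4-methylcyclohex-2-en-1-yl]oxy}methyl)stannane
Conditions: KH, 18-crown-6 (cat.), Bu3SnCH2I, THF, 0 °C to rt
Reagents that add atoms: tributyl(iodomethyl)stannane, CCCC[Sn](CCCC)(CCCC)CI
Why: Williamson etherification of the potassium alkoxide with the primary iodide; the carbinol center is not touched.

Step 7
Reactants: 9
Product: 11 [(5S,6R)-5-methylcyclohex-1-ene-1,5,6-triyl]trimethanol, via homoallylic alcohol 10 (not isolated)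
Conditions: n-BuLi, THF, −78 to −20 °C; then HCl, MeOH, rt
Reagents that add atoms: none
Why: [2,3]-Wittig–Still rearrangement: tin–lithium exchange gives the α-alkoxy organolithium, which shifts suprafacially, so the new C5–C6 bond forms on the face that the C1–O bond occupied (cis to the C4 methyl group) while the double bond moves to C1=C10; acid methanolysis then removes both silyl ethers.

**Ring C**

Step 8
Reactants: 12 4,4-diethoxybut-1-yne; 13 methyl chlorooxoacetate
Product: 15 methyl (3E)-6,6-diethoxy-2-oxohex-3-enoate, via alkenylzirconocene 14 (not isolated)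
Conditions: Cp2Zr(H)Cl, CH2Cl2, rt; then 13, CuBr·SMe2 (10 mol %), 0 °C
Reagents that add atoms: none
Why: Syn hydrozirconation of the terminal alkyne and copper-catalyzed acylation of the alkenylzirconocene with the acid chloride give the (E)-β,γ-unsaturated α-keto ester; the acetal is inert to both reagents.

Step 9
Reactants: 15; 16 acetone
Product: 19 methyl (5R)-5-(2,2-diethoxyethyl)-3-oxocyclohex-1-ene-1-carboxylate, via Michael adduct 17 (not isolated), via aldol 18 (not isolated)
Conditions: 9-amino-9-deoxy-epi-quinidine or 9-amino-9-deoxy-epi-quinine (20 mol %, whichever pseudoenantiomer gives 19), PhCO2H (40 mol %), acetone, rt to 45 °C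
Reagents that add atoms: none
Why: Primary-amine-catalyzed Michael addition of acetone (as its enamine) to the β,γ-unsaturated α-keto ester, the cinchona-derived catalyst selecting the enone face that sets C13, followed by intramolecular aldol addition of the methyl ketone to the keto ester carbonyl and dehydration (Robinson-type annulation).

Step 10
Reactants: 19
Product: 20 methyl (3R,5S)-5-(2,2-diethoxyethyl)-3-hydroxycyclohex-1-ene-1-carboxylate
Conditions: (S)-Me-CBS (20 mol %), catecholborane, toluene, −78 °C
Reagents that add atoms: none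
Why: Corey–Bakshi–Shibata 1,2-reduction under reagent control, the alkenyl flank acting as the large group, should give the (3R)-alcohol trans to the C13 side chain, against the weak cis preference of the substrate.

Step 11
Reactants: 20
Product: 21 methyl (3R,5S)-3-hydroxy-5-(2-oxoethyl)cyclohex-1-ene-1-carboxylate
Conditions: PPTS (cat.), acetone/H2O, 40 °C
Reagents that add atoms: water, O
Why: Acid-catalyzed acetal hydrolysis; the allylic alcohol next to the electron-poor enoate does not ionize, and the trans 1,3-arrangement prevents lactol formation.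

**Union and completion**

Step 12
Reactants: 21; 11
Product: 23 silaketal diol (iPr2Si bridge from O11 of ring C to O20 of ring A), via chlorosilane 22 (not isolated)
Conditions: i-Pr2SiCl2 (3 equiv), imidazole, CH2Cl2, 0 °C; excess silane removed in vacuo; then 11, imidazole, DMF, −20 °C to rt
Reagents that add atoms: dichlorodi(propan-2-yl)silane, CC(C)[Si](Cl)(Cl)C(C)C
Why: Stepwise formation of an unsymmetrical dialkoxysilane: the hindered secondary alcohol is silylated first with excess dichlorosilane, and the bulky chlorosilane should then take the only unhindered primary hydroxyl of the triol (allylic C20–OH; the C6 and C18 hydroxyls are β-branched and neopentyl).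

Step 13
Reactants: 23
Product: 24 bis-TBS silaketal (C6 and C18 hydroxyls silylated)
Conditions: TBSCl, imidazole, DMAP (cat.), DMF, rt
Reagents that add atoms: tert-butyl(chloro)dimethylsilane, CC(C)(C)[Si](C)(C)Cl
Why: Silylation of the two remaining primary alcohols without a silyl triflate, so that the aldehyde is not enolized.

Step 14
Reactants: 24
Product: 26 methyl 6,18-bis(TBS-oxy)-15-hydroxy-11,20-(diisopropylsilanediyldioxy)-17-nor-6,7-secokauran-7-oate (C15 epimers), via ester enolate 25 (not isolated)
Conditions: Fe(acac)3 (30 mol %), PhSiH3 (3 equiv), EtOH/THF (2:1), 0.005 M, degassed, 40 °C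
Reagents that add atoms: none
Why: Proposed new method: Fe(acac)3 and PhSiH3 give an iron hydride that transfers a hydrogen atom to C1 of the electron-rich trisubstituted ring-A alkene (the enoate and the aldehyde are poor acceptors), the tertiary C10 radical adds to C9 at the β-carbon of the ring-C enoate, divalent iron reduces the α-ester radical at C8 to the enolate 25, and this adds to the aldehyde; the closest known reaction types are the hydrogen-atom-transfer Giese addition with aldol termination (reductive radical–polar crossover annulation) and the silaketal-tethered radical cyclization run with tin hydride. Forming C9–C10 closes the seven-membered 1,3-dioxa-2-silepane ring in the 7-exo-trig mode, and forming C8–C15 closes the five-membered ring D of the bicyclo[3.2.1]octane in the 5-exo-trig aldol mode. C9 is controlled by the tether: with the C13 side chain equatorial the C11–O bond is pseudoaxial, so the silicon bridge holds C10 on the O11 face of C9, the face that an untethered radical would avoid. C10 is controlled by ring A, the new bond forming anti to the neighbouring C5 silyloxymethyl group and away from the axial C4 methyl group, and C8 is controlled by C13, whose side chain can reach the enolate only on its own face; the C15 carbinol is not controlled and is oxidized in step 15. The step needs ring closure to outrun loss of the tertiary radical, which high dilution and its reversible generation favor, and attack at C9 instead of C8, which the polarity of the enoate and the exo mode secure.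

Step 15
Reactants: 26
Product: 27 methyl 6,18-bis(TBS-oxy)-11,20-(diisopropylsilanediyldioxy)-15-oxo-17-nor-6,7-secokauran-7-oate
Conditions: Dess–Martin periodinane, NaHCO3, CH2Cl2, 0 °C to rt
Reagents that add atoms: none
Why: Dess–Martin oxidation of the only free hydroxyl; both C15 epimers converge on one ketone, and the buffer spares the silaketal.

Step 16
Reactants: 27
Product: 30 methyl 6,18-bis(TBS-oxy)-11,20-(diisopropylsilanediyldioxy)-15-oxo-6,7-secokaur-16-en-7-oate, via Mannich base 28 (not isolated), via ammonium iodide 29 (not isolated)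
Conditions: LiHMDS, THF, −78 °C; CH2=NMe2+ I−, −78 to 0 °C; then MeI, CH2Cl2, rt; then sat. aq. NaHCO3
Reagents that add atoms: N,N-dimethylmethaniminium iodide (Eschenmoser's salt), C=[N+](C)C.[I-]
Why: Enolization at C16, the only enolizable position (C8 is quaternary), Mannich reaction with Eschenmoser's salt, N-methylation and base-induced β-elimination give the exocyclic enone, a standard α-methylenation of 15-oxokauranes.

Step 17
Reactants: 30
Product: 32 target CNP0152458.1, via tetrol ester 31 (not isolated)
Conditions: HF·pyridine, THF/pyridine, 0 °C to rt; then CSA (cat.), toluene, 50 °C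
Reagents that add atoms: none
Why: Fluoride cleaves both silyl ethers and the silaketal, and the freed C20 hydroxyl closes the six-membered lactone on the C7 ester by acid-catalyzed transesterification (the other hydroxyls could give only seven-membered or larger rings); acidic conditions avoid retro-Claisen cleavage of the β-keto ester.

**Compound list**

1 | methacrolein (2-methylprop-2-enal) | CC(=C)C=O | starting material
2 | (1E)-3-{[tert-butyl(dimethyl)silyl]oxy}-N,N-dimethylbuta-1,3-dien-1-amine (Rawal's diene) | CN(C)/C=C/C(=C)O[Si](C)(C)C(C)(C)C | starting material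
3 | (1S,2R)-4-{[tert-butyl(dimethyl)silyl]oxy}-2-(dimethylamino)-1-methylcyclohex-3-ene-1-carbaldehyde (endo adduct, NMe2 cis to CHO) | O=C[C@@]1(C)CCC(O[Si](C)(C)C(C)(C)C)=C[C@H]1N(C)C | intermediate
4 | [(1S,2R)-4-{[tert-butyl(dimethyl)silyl]oxy}-2-(dimethylamino)-1-methylcyclohex-3-en-1-yl]methanol | OC[C@@]1(C)CCC(O[Si](C)(C)C(C)(C)C)=C[C@H]1N(C)C | intermediate
5 | (4S)-4-(hydroxymethyl)-4-methylcyclohex-2-en-1-one | O=C1C=C[C@@](C)(CO)CC1 | intermediate
6 | (4S)-2,4-bis(hydroxymethyl)-4-methylcyclohex-2-en-1-one | O=C1C(CO)=C[C@@](C)(CO)CC1 | intermediate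
7 | (4S)-2,4-bis({[tert-butyl(dimethyl)silyl]oxy}methyl)-4-methylcyclohex-2-en-1-one | O=C1C(CO[Si](C)(C)C(C)(C)C)=C[C@@](C)(CO[Si](C)(C)C(C)(C)C)CC1 | intermediate
8 | (1S,4S)-2,4-bis({[tert-butyl(dimethyl)silyl]oxy}methyl)-4-methylcyclohex-2-en-1-ol (OH cis to the ring methyl) | O[C@@H]1C(CO[Si](C)(C)C(C)(C)C)=C[C@@](C)(CO[Si](C)(C)C(C)(C)C)CC1 | intermediate
9 | tributyl({[(1S,4S)-2,4-bis({[tert-butyl(dimethyl)silyl]oxy}methyl)-4-methylcyclohex-2-en-1-yl]oxy}methyl)stannane | CCCC[Sn](CCCC)(CCCC)CO[C@@H]1C(CO[Si](C)(C)C(C)(C)C)=C[C@@](C)(CO[Si](C)(C)C(C)(C)C)CC1 | intermediate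
10 | [(1R,6S)-2,6-bis({[tert-butyl(dimethyl)silyl]oxy}methyl)-6-methylcyclohex-2-en-1-yl]methanol | CC(C)(C)[Si](C)(C)OCC1=CCC[C@](C)(CO[Si](C)(C)C(C)(C)C)[C@H]1CO | intermediate
11 | [(5S,6R)-5-methylcyclohex-1-ene-1,5,6-triyl]trimethanol (ring-A triol; 6-CH2OH cis to the methyl) | OCC1=CCC[C@](C)(CO)[C@H]1CO | intermediate
12 | 4,4-diethoxybut-1-yne | C#CCC(OCC)OCC | starting material
13 | methyl chlorooxoacetate | COC(=O)C(Cl)=O | starting material
14 | chlorobis(cyclopentadienyl)[(1E)-4,4-diethoxybut-1-en-1-yl]zirconium | CCOC(C/C=C/[Zr](Cl)(C1C=CC=C1)C1C=CC=C1)OCC | intermediate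
15 | methyl (3E)-6,6-diethoxy-2-oxohex-3-enoate | CCOC(C/C=C/C(=O)C(=O)OC)OCC | intermediate
16 | acetone | CC(C)=O | starting material
17 | methyl (4R)-4-(2,2-diethoxyethyl)-2,6-dioxoheptanoate | COC(=O)C(=O)C[C@H](CC(OCC)OCC)CC(C)=O | intermediate
18 | methyl (5R)-5-(2,2-diethoxyethyl)-1-hydroxy-3-oxocyclohexane-1-carboxylate (C1 epimers) | COC(=O)C1(O)CC(=O)C[C@@H](CC(OCC)OCC)C1 | intermediate
19 | methyl (5R)-5-(2,2-diethoxyethyl)-3-oxocyclohex-1-ene-1-carboxylate | COC(=O)C1=CC(=O)C[C@@H](CC(OCC)OCC)C1 | intermediate
20 | methyl (3R,5S)-5-(2,2-diethoxyethyl)-3-hydroxycyclohex-1-ene-1-carboxylate (trans) | COC(=O)C1=C[C@H](O)C[C@@H](CC(OCC)OCC)C1 | intermediate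
21 | methyl (3R,5S)-3-hydroxy-5-(2-oxoethyl)cyclohex-1-ene-1-carboxylate | COC(=O)C1=C[C@H](O)C[C@@H](CC=O)C1 | intermediate
22 | methyl (3R,5S)-3-{[chlorodi(propan-2-yl)silyl]oxy}-5-(2-oxoethyl)cyclohex-1-ene-1-carboxylate | COC(=O)C1=C[C@H](O[Si](Cl)(C(C)C)C(C)C)C[C@@H](CC=O)C1 | intermediate
23 | methyl (3R,5S)-3-{[{[(5S,6R)-5,6-bis(hydroxymethyl)-5-methylcyclohex-1-en-1-yl]methoxy}di(propan-2-yl)silyl]oxy}-5-(2-oxoethyl)cyclohex-1-ene-1-carboxylate | COC(=O)C1=C[C@H](O[Si](C(C)C)(C(C)C)OCC2=CCC[C@](C)(CO)[C@H]2CO)C[C@@H](CC=O)C1 | intermediate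
24 | methyl (3R,5S)-3-{[{[(5S,6R)-5,6-bis({[tert-butyl(dimethyl)silyl]oxy}methyl)-5-methylcyclohex-1-en-1-yl]methoxy}di(propan-2-yl)silyl]oxy}-5-(2-oxoethyl)cyclohex-1-ene-1-carboxylate | COC(=O)C1=C[C@H](O[Si](C(C)C)(C(C)C)OCC2=CCC[C@](C)(CO[Si](C)(C)C(C)(C)C)[C@H]2CO[Si](C)(C)C(C)(C)C)C[C@@H](CC=O)C1 | intermediate
25 | ester enolate after 7-exo addition of C10 to C9 (iron-bound; drawn as the anion) | COC([O-])=C1C[C@H](CC=O)C[C@@H](O2)[C@H]1[C@@]3(CCC[C@](C)(CO[Si](C)(C)C(C)(C)C)[C@H]3CO[Si](C)(C)C(C)(C)C)CO[Si]2(C(C)C)C(C)C | intermediate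
26 | methyl 6,18-bis(TBS-oxy)-15-hydroxy-11,20-(diisopropylsilanediyldioxy)-17-nor-6,7-secokauran-7-oate (C15 epimers; O11 cis to C10 on ring C) | C1C(O)[C@]2(C(=O)OC)C[C@H]1C[C@@H](O3)[C@H]2[C@@]1(CCC[C@](C)(CO[Si](C)(C)C(C)(C)C)[C@H]1CO[Si](C)(C)C(C)(C)C)CO[Si]3(C(C)C)C(C)C | intermediate
27 | methyl 6,18-bis(TBS-oxy)-11,20-(diisopropylsilanediyldioxy)-15-oxo-17-nor-6,7-secokauran-7-oate | C1C(=O)[C@]2(C(=O)OC)C[C@H]1C[C@@H](O3)[C@H]2[C@@]1(CCC[C@](C)(CO[Si](C)(C)C(C)(C)C)[C@H]1CO[Si](C)(C)C(C)(C)C)CO[Si]3(C(C)C)C(C)C | intermediate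
28 | 16-[(dimethylamino)methyl] derivative of 27 (C16 epimers) | CN(C)CC1C(=O)[C@]2(C(=O)OC)C[C@H]1C[C@@H](O3)[C@H]2[C@@]1(CCC[C@](C)(CO[Si](C)(C)C(C)(C)C)[C@H]1CO[Si](C)(C)C(C)(C)C)CO[Si]3(C(C)C)C(C)C | intermediate
29 | 16-[(trimethylammonio)methyl] derivative of 27, iodide | C[N+](C)(C)CC1C(=O)[C@]2(C(=O)OC)C[C@H]1C[C@@H](O3)[C@H]2[C@@]1(CCC[C@](C)(CO[Si](C)(C)C(C)(C)C)[C@H]1CO[Si](C)(C)C(C)(C)C)CO[Si]3(C(C)C)C(C)C.[I-] | intermediate
30 | methyl 6,18-bis(TBS-oxy)-11,20-(diisopropylsilanediyldioxy)-15-oxo-6,7-secokaur-16-en-7-oate | C=C1C(=O)[C@]2(C(=O)OC)C[C@H]1C[C@@H](O3)[C@H]2[C@@]1(CCC[C@](C)(CO[Si](C)(C)C(C)(C)C)[C@H]1CO[Si](C)(C)C(C)(C)C)CO[Si]3(C(C)C)C(C)C | intermediate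
31 | methyl 6,11,18,20-tetrahydroxy-15-oxo-6,7-secokaur-16-en-7-oate | C=C1C(=O)[C@]2(C(=O)OC)C[C@H]1C[C@@H](O)[C@H]2[C@@]1(CCC[C@](C)(CO)[C@H]1CO)CO | intermediate
32 | CNP0152458.1 (6,11,18-trihydroxy-15-oxo-6,7-secokaur-16-en-7,20-olide skeleton) | C=C1C(=O)[C@]23C[C@H]1C[C@@H](O)[C@H]2[C@@]1(CCC[C@](C)(CO)[C@H]1CO)COC3=O | target

**Totals and risks**

Total step count: 17 (7 for ring A, 4 for ring C, 6 after their union). Longest linear sequence: 13 steps (steps 1–7, then 12–17).

Step 14 (Proposed new method). The tertiary radical may be quenched (reduced or returned to the alkene) faster than the seven-membered ring closes, or the iron enolate may be protonated before the aldol, so that open-chain reduction products form. The fallback uses known reaction types and runs from 24 back to 27. The aldehyde of 24 is homologated with dimethyl (1-diazo-2-oxopropyl)phosphonate and K2CO3 in MeOH (Ohira–Bestmann) to the terminal alkyne F1. Cobalt-hydride Markovnikov hydrobromination of the ring-A alkene (Co(acac)2, t-BuOOH, Et3SiH, TsBr) gives the tertiary bromide F2. Slow addition of Bu3SnH and AIBN in benzene at 80 °C then runs a classical chain cascade: the C10 radical closes the same silaketal ring onto C9, and the C8 radical closes ring D by 5-exo-dig attack on the alkyne, to give the 15-methylene compound F3. Ozonolysis (O3, CH2Cl2, −78 °C; then PPh3) cleaves the exocyclic alkene to the ketone 27, so step 15 is not needed.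

Step 3. Addition of DMAP to the β-carbon next to the quaternary center may be too slow, so the hydroxymethylation stalls and the enone is lost to side reactions. The fallback runs from 5 back to 6: α-iodination with I2 and pyridine in CH2Cl2 gives the iodoenone F4, and Stille coupling with (tributylstannyl)methanol (Pd(PPh3)4, dioxane, 90 °C) installs the hydroxymethyl group.

Step 9. Enantioface discrimination in the Michael addition to an aliphatic keto ester may be poor, or reversible Michael addition may erode it. The fallback runs from 15 and 16 back to 20. The annulation is run with pyrrolidinium acetate to give racemic enone, that is 19 together with its enantiomer F5. The reagent-controlled CBS reduction of step 10 is then applied to the racemate; it should convert 19 into 20 and F5 into the cis alcohol F6, a diastereomer removed by chromatography, so that the absolute configuration of ring C comes from the reduction.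

**Further compounds**

F1 | step 14 | alkyne analogue of 24 (prop-2-yn-1-yl in place of 2-oxoethyl at C13) | COC(=O)C1=C[C@H](O[Si](C(C)C)(C(C)C)OCC2=CCC[C@](C)(CO[Si](C)(C)C(C)(C)C)[C@H]2CO[Si](C)(C)C(C)(C)C)C[C@@H](CC#C)C1
F2 | step 14 | tertiary C10 bromide from F1 (C10 epimers) | COC(=O)C1=C[C@H](O[Si](C(C)C)(C(C)C)OCC2(Br)CCC[C@](C)(CO[Si](C)(C)C(C)(C)C)[C@H]2CO[Si](C)(C)C(C)(C)C)C[C@@H](CC#C)C1
F3 | step 14 | 15-methylene analogue of 27 (C15=CH2 in place of C15=O) | C1C(=C)[C@]2(C(=O)OC)C[C@H]1C[C@@H](O3)[C@H]2[C@@]1(CCC[C@](C)(CO[Si](C)(C)C(C)(C)C)[C@H]1CO[Si](C)(C)C(C)(C)C)CO[Si]3(C(C)C)C(C)C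
F4 | step 3 | (4S)-4-(hydroxymethyl)-2-iodo-4-methylcyclohex-2-en-1-one | O=C1C(I)=C[C@@](C)(CO)CC1
F5 | step 9 | methyl (5S)-5-(2,2-diethoxyethyl)-3-oxocyclohex-1-ene-1-carboxylate | COC(=O)C1=CC(=O)C[C@H](CC(OCC)OCC)C1
F6 | step 9 | methyl (3R,5R)-5-(2,2-diethoxyethyl)-3-hydroxycyclohex-1-ene-1-carboxylate (cis) | COC(=O)C1=C[C@H](O)C[C@H](CC(OCC)OCC)C1
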